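Readings and results are calculated with constants of no real substance.

**Small charge.** A small charge of free enzyme, 0.052 mol% in the winter run, makes target from starting material and second substrate, and second substrate also consumes target. You want the target from four set-ups.

| setting | winter | noon | cedar | alder | maple | ash |
|---|---|---|---|---|---|---|
| starting material | 0.020 M | 0.020 M | 0.020 M | 0.020 M | 0.020 M | 0.020 M |
| second substrate | 0.70 equiv | 0.70 equiv | 0.700 equiv | 0.700 equiv (fed, over 2.50 h) | 0.700 equiv | 0.700 equiv |
| free enzyme | 0.052 mol% | 0.1 mol% | 0.052 mol% | 0.052 mol% | 0.052 mol% | 0.052 mol% |
| remark | run made earlier | run made earlier | a single well-mixed tank run continuously and read at steady state, 25.0 h in it on average | all but second substrate at the start; second substrate goes in evenly over 2.50 h, the run ends at 2.5 h | a single well-mixed tank run continuously and read at steady state, 2.5 h in it on average | everything together in a closed stirred flask, run for 2.5 h |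
| time |  |  |  | 2.5 h |  | 2.5 h |

winter run (percent of the starting material charged)

| time / h | target / % | starting material / % |
|---|---|---|
| 0.667 | 26.6 | 51.4 |
| 1.33 | 28.2 | 51.0 |
| 2.00 | 27.5 | 51.5 |
| 2.50 | 27.0 | 51.3 |

noon run (percent of the starting material charged)

| time / min | target / % | starting material / % |
|---|---|---|
| 4.00 | 15.4 | 79.9 |
| 8.00 | 27.4 | 62.7 |
| 12.0 | 33.1 | 51.8 |
| 15.0 | 36.1 | 48.6 |

(standard deviation of a reading: 0.5 percentage points)

- the stated concentrations are those of everything mixed, before any reaction; amounts are the same in each set-up
- the numbers in the tables scatter with a standard deviation of 0.5 percentage points
- steps thought possible: starting material + free enzyme <-> first complex; first complex -> loaded enzyme + first product; second substrate + loaded enzyme <-> second complex; second complex -> free enzyme + target; second substrate + target -> over-reaction product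
- the feed brings no volume worth counting
- the earlier runs were made in a closed, stirred flask

- the set-up with the highest amount of target at the outlet or at the end, in percent of the starting material put in ("none" if the first two lie within 2 percentage points) (cedar / alder / maple / ash / none)
- amount of target at the outlet or at the end, in percent of the starting material put in, cedar
- amount of target at the outlet or at the end, in percent of the starting material put in, alder
- amount of target at the outlet or at the end, in percent of the starting material put in, maple
- amount of target at the outlet or at the end, in percent of the starting material put in, ash

**The ledger.** Each target takes one second substrate and one starting material. Each over-reaction product takes two second substrate and one starting material. So second substrate used is twice the starting material lost, minus the target, in percent of starting material charged; the enzyme charge, at most 0.1 mol%, is too small to count against a scatter of 0.5 percentage points. Subtract that from the charge and you have the ledger, the second substrate left. At the last winter reading it is −0.400%.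

**The curve.** The noon run draws it. The ledger leaves 45.2% at 4.00 min, a steep start, then 22.8% at 8.00 min and 6.70% at 12.0 min. The knee comes near 15.0 min, with 3.30% left and target at 36.1%.

The winter run, with about half the enzyme, passes its knee before its first reading: at 0.667 h the ledger already reads −0.600%, zero within the scatter. Second substrate, the limiting reagent, is spent there, and target stays level near 27.0%.

**My reckoning.** Ash repeats the winter recipe, so I expect about 27.0% there.

**The forecast.** It says 25.2% for cedar, 31% for alder, 24% for maple and 27.3% for ash, with alder best. Its ground: “The plateau is therefore a spent-reagent end, not a stalled enzyme.”

**The result.** The flask gives 28.3% for cedar, 34.8% for alder, 26.8% for maple and 27.3% for ash. So alder leads, by 6.5 points over cedar, as forecast.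

    starting material + free enzyme ⇌ first complex (K = 11.0 M⁻¹, k = 26000 M⁻¹ s⁻¹)
    first complex → loaded enzyme + first product (k = 150 s⁻¹)
    second substrate + loaded enzyme ⇌ second complex (K = 200 M⁻¹, k = 2300 M⁻¹ s⁻¹)
    second complex → free enzyme + target (k = 1.30 s⁻¹)
    second substrate + target → over-reaction product (k = 0.180 M⁻¹ s⁻¹)

**What held.** Slow dosing is part of alder's lead: take it away and alder falls from 34.8% to 27.3%. The largest single effect on alder's lead over maple is the step of second substrate + target to over-reaction product: take that step away and maple minus alder moves from −8 points to 0.2 points. Winter's ledger stood at −0.400%. The same reckoning gives cedar 0.123% left, beside 0.226% from its tank level 4.53 × 10⁻⁵ M. For maple it gives 2.26%, beside 2.36% from its tank level 4.72 × 10⁻⁴ M.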